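**Plan**

1. Guaiane numbering is used. Unprimed atoms belong to the half with the tertiary alcohol, primed atoms to the half with the spiro centre C4'.
2. The retrosynthesis first cuts the cyclohexene at C2–C4' and C14–C15' (retro-Diels–Alder), giving diosphenol diene 23 and dehydrozaluzanin C 18, both from one monomer. In the monomer it then cuts O–C12, C6–C7, C7=C11 (olefination), C4=C5 (aldol) and C8–C9 (allyl anion plus epoxide), back to (R)-limonene.
3. Enabling feature: in each half the γ-lactone (O, C6, C7, C11, C12) is fused to the cycloheptane (C1, C5–C10) along C6–C7 and carries the exocyclic C11=C13. C6(O)–C7–C11(=C13) is therefore a homoallylic alcohol. Both C6 (a carbonyl carbon) and C7 (an enoate β-carbon) are acceptors. A CH2SiMe3 helper on C11 turns C7 into a donor and leaves in the same event.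
4. Ring order in the forward direction: the cyclopentene comes first (ring contraction of the limonene ring). The cycloheptane and lactone then form together in the key step. The cyclohexene with the spiro centre comes last, by the dimerising cycloaddition.
5. Stereochemistry: C1 comes from limonene and C5 from kinetic protonation anti to the C1 side chain. C6 and C7 are set in the key step. C2 and C4' are set in the Diels–Alder step (convex α-face of 18, carbonyl endo, β-face of 23).
6. Both halves come from 18, so the bond made in step 8 ends up as C6–C7 and as C6'–C7' of the target.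

Key step: step 8

Remark: 11, 12 and 13 are carried as E/Z mixtures at C7=C11, because this geometry disappears when C11=C13 is formed. Their SMILES leave it open. Compound 10 is racemic.

**Step 1**
Reactants: 1 (R)-(+)-limonene; 2 ethylene oxide
Product: 4 (R)-4-(4-methylcyclohex-3-en-1-yl)pent-4-en-1-ol, via allyllithium 3 (not isolated)
Conditions: n-BuLi, TMEDA, hexane, rt; then 2, THF, −78 °C → rt; H2O
Reagents that add atoms: none
Why: Kinetic allylic metalation by n-BuLi·TMEDA takes place at the isopropenyl methyl group, and the 2-substituted allyllithium opens the epoxide in an SN2 reaction, which adds C8 and C7 and leaves the chiral-pool stereocentre (future C1) untouched.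

**Step 2**
Reactants: 4 (R)-4-(4-methylcyclohex-3-en-1-yl)pent-4-en-1-ol
Product: 5 (R)-3-(5-hydroxypent-1-en-2-yl)-6-oxoheptanal
Conditions: O3 (1 equiv, Sudan Red 7B as end-point indicator), CH2Cl2/MeOH, −78 °C; Me2S, −78 °C → rt
Reagents that add atoms: ozone, [O-][O+]=O
Why: In this chemoselective ozonolysis the trisubstituted ring alkene is more electron-rich than the 1,1-disubstituted C10=C14 alkene, so one equivalent of ozone should cleave only the ring, and the reductive work-up gives the keto aldehyde.

**Step 3**
Reactants: 5 (R)-3-(5-hydroxypent-1-en-2-yl)-6-oxoheptanal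
Product: 6 (S)-5-(5-hydroxypent-1-en-2-yl)-2-methylcyclopent-1-ene-1-carbaldehyde
Conditions: piperidine (cat.), AcOH (cat.), toluene, 80 °C, Dean–Stark
Reagents that add atoms: none
Why: In this intramolecular aldol condensation the piperidine enamine of the aldehyde (C5) attacks the methyl ketone (C4) to close the five-membered ring, and dehydration gives the tetrasubstituted enal without touching C1.

**Step 4**
Reactants: 6 (S)-5-(5-hydroxypent-1-en-2-yl)-2-methylcyclopent-1-ene-1-carbaldehyde
Product: 7 (S)-2-methyl-5-(5-oxopent-1-en-2-yl)cyclopent-1-ene-1-carbaldehyde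
Conditions: DMP, CH2Cl2, 0 °C → rt
Reagents that add atoms: none
Why: Dess–Martin oxidation converts the only alcohol (C7) into the aldehyde under conditions that leave the enal and the 1,1-disubstituted alkene alone.

**Step 5**
Reactants: 8 trimethyl phosphonoacetate; 9 (iodomethyl)trimethylsilane
Product: 10 methyl 2-(dimethoxyphosphoryl)-3-(trimethylsilyl)propanoate
Conditions: NaH, DME, 0 °C; then 9, 70 °C
Reagents that add atoms: none
Why: SN2 alkylation of the stabilised phosphonate carbanion by the primary iodide installs C13 with its silyl helper on the future C11.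

**Step 6**
Reactants: 7 (S)-2-methyl-5-(5-oxopent-1-en-2-yl)cyclopent-1-ene-1-carbaldehyde; 10 methyl 2-(dimethoxyphosphoryl)-3-(trimethylsilyl)propanoate
Product: 11 methyl 6-[(S)-2-formyl-3-methylcyclopent-2-en-1-yl]-2-[(trimethylsilyl)methyl]hepta-2,6-dienoate
Conditions: 10, NaH, THF, 0 °C; then 7 (1 equiv), −78 → 0 °C
Reagents that add atoms: none
Why: In this Horner–Wadsworth–Emmons olefination the unhindered aliphatic C7 aldehyde reacts far faster than the conjugated, tetrasubstituted C6 enal, so one equivalent of the anion should form only C7=C11.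

**Step 7**
Reactants: 11 methyl 6-[(S)-2-formyl-3-methylcyclopent-2-en-1-yl]-2-[(trimethylsilyl)methyl]hepta-2,6-dienoate
Product: 13 methyl 6-[cis-2-formyl-3-methylcyclopent-3-en-1-yl]-2-[(trimethylsilyl)methyl]hepta-2,6-dienoate (1αH 5αH), via potassium dienolate 12 (not isolated)
Conditions: KOt-Bu (1.1 equiv), THF, −78 → −40 °C; cannulated into AcOH, THF, −78 °C; used crude
Reagents that add atoms: none
Why: In this deconjugative protonation, γ-deprotonation of the 2-methylcycloalkenyl aldehyde at the ring CH2 (C3) gives the endocyclic dienolate, whose kinetic protonation occurs at the α-carbon C5 from the face opposite the C1 side chain, which sets H5 α (cis to H1) and moves the alkene to C3=C4.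

**Step 8**
Reactants: 13 methyl 6-[cis-2-formyl-3-methylcyclopent-3-en-1-yl]-2-[(trimethylsilyl)methyl]hepta-2,6-dienoate
Product: 15 1αH,5αH,6βH,7αH-guaia-3,10(14),11(13)-trien-12,6-olide, via hydroxy ester 14 (not isolated)
Conditions: TiCl4 (1.1 equiv), CH2Cl2, −78 → −40 °C; H2O; then PPTS (cat.), toluene, 50 °C
Reagents that add atoms: none
Why: TiCl4 binds the C6 aldehyde and C7, the γ-carbon of the 2-(trimethylsilylmethyl)enoate, attacks it in an anti-SE2' sense; the β-silyl cation at C11 loses its silyl group to chloride, which creates the C11=C13 methylene, and the C6 oxygen then acylates on C12 to close the lactone. The closest known reaction type is the intramolecular Hosomi–Sakurai allylation of ω-formyl 2-(silylmethyl)alk-2-enoates followed by lactonisation, which is established for α-methylene-γ-butyrolactones fused to six- and seven-membered carbocycles. The cycloheptane closes in a 7-exo-trig mode (the carbonyl oxygen and C11 both stay outside the new ring) and the lactone in a 5-exo-trig acyl substitution. C6 is controlled by C5 and the tether: the C5–C4 bond stands anti to the incoming C7, the Ti-bound oxygen lies next to H5 and C7 arrives from the C1 side, which leaves H6 β and O6 α. C7 is controlled by the chair-like seven-membered transition state in which the C6–O and C7–C11 bonds are both pseudo-equatorial, which should give H7 α and the trans ring fusion from either enoate geometry. The step needs the ester-deactivated allylsilane to win over the C10=C14 and C3=C4 alkenes and over enolisation at C5; only C7 can reach C6 through an unstrained ring (ene or Prins alternatives would be four-membered or five-membered endo closures), and the low temperature and short contact time protect C5.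

**Step 9**
Reactants: 15 1αH,5αH,6βH,7αH-guaia-3,10(14),11(13)-trien-12,6-olide
Product: 16 3α,4α-epoxy-1αH,5αH-guaia-10(14),11(13)-dien-12,6α-olide
Conditions: mCPBA (1 equiv), CH2Cl2, 0 °C
Reagents that add atoms: mCPBA, OOC(=O)c1cccc(Cl)c1
Why: Prilezhaev epoxidation picks the only trisubstituted, electron-rich alkene (C3=C4) and approaches the convex α-face of the cis-fused bicycle; both new centres are removed again in steps 10 and 11.

**Step 10**
Reactants: 16 3α,4α-epoxy-1αH,5αH-guaia-10(14),11(13)-dien-12,6α-olide
Product: 17 3α-hydroxy-1αH,5αH-guaia-4(15),10(14),11(13)-trien-12,6α-olide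
Conditions: Al(OiPr)3, toluene, 110 °C
Reagents that add atoms: none
Why: In this epoxide to allylic alcohol isomerisation the aluminium centre binds the epoxide oxygen, the tertiary C4–O bond breaks and an isopropoxide ligand removes a proton from the unhindered C15 methyl group, which gives the exocyclic C4=C15 alkene and keeps the C3–O bond.

**Step 11**
Reactants: 17 3α-hydroxy-1αH,5αH-guaia-4(15),10(14),11(13)-trien-12,6α-olide
Product: 18 dehydrozaluzanin C
Conditions: DMP, CH2Cl2, rt
Reagents that add atoms: none
Why: Dess–Martin oxidation of the allylic alcohol gives the α-methylene cyclopentanone under neutral conditions that do not isomerise the exocyclic alkenes or epimerise C5.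

**Step 12**
Reactants: 18 dehydrozaluzanin C (part of the material)
Product: 19 3-(trimethylsilyloxy)guaia-2,4(15),10(14),11(13)-tetraen-12,6α-olide
Conditions: TMSOTf, Et3N, CH2Cl2, −78 → 0 °C
Reagents that add atoms: TMSOTf, C[Si](C)(C)OS(=O)(=O)C(F)(F)F
Why: Soft enolisation of the ketone can only go toward C2, the sole α-carbon with hydrogens, and the mild amine base spares the α-methylene lactone.

**Step 13**
Reactants: 19 3-(trimethylsilyloxy)guaia-2,4(15),10(14),11(13)-tetraen-12,6α-olide
Product: 21 2α-hydroxydehydrozaluzanin C, via silyloxy ketone 20 (not isolated)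
Conditions: DMDO (1 equiv), acetone/CH2Cl2, −78 → −20 °C; then AcOH, THF/H2O, 0 °C
Reagents that add atoms: dimethyldioxirane, CC1(C)OO1
Why: In this Rubottom oxidation the silyl enol ether C2=C3 is by far the most electron-rich alkene and is epoxidised from the convex α-face opposite C10, and silyl migration and hydrolysis give the α-ketol, whose C2 configuration is erased in step 14.

**Step 14**
Reactants: 21 2α-hydroxydehydrozaluzanin C; 18 dehydrozaluzanin C
Product: 24 target CNP0269880.2, via 2,3-diketone 22 (not isolated), via diosphenol diene 23 (not isolated)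
Conditions: DMP (1.05 equiv), CH2Cl2, 0 °C; then 18 (3 equiv), BHT (cat.), 40 °C, dark, argon
Reagents that add atoms: none
Why: Dess–Martin oxidation gives the 1,2-dione, which enolises toward C1 to the diosphenol, whose ring-locked s-cis diene C2=C1–C10=C14 should undergo an intermolecular Diels–Alder reaction with the exocyclic enone C4'=C15' of 18 in the "ortho" sense (C14–C15' and C2–C4'); the dienophile offers its convex α-face with the C3' carbonyl endo and the bulky C5' side exo, which corresponds to the β-face of the diene and sets C4' and C2 (OH α) suprafacially.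

**Compound list**

1 | (R)-(+)-limonene | CC1=CC[C@@H](CC1)C(C)=C | starting material
2 | ethylene oxide | C1CO1 | starting material
3 | 2-[(R)-4-methylcyclohex-3-en-1-yl]allyllithium | CC1=CC[C@@H](CC1)C(=C)C[Li] | intermediate
4 | (R)-4-(4-methylcyclohex-3-en-1-yl)pent-4-en-1-ol | CC1=CC[C@@H](CC1)C(=C)CCCO | intermediate
5 | (R)-3-(5-hydroxypent-1-en-2-yl)-6-oxoheptanal | CC(=O)CC[C@H](CC=O)C(=C)CCCO | intermediate
6 | (S)-5-(5-hydroxypent-1-en-2-yl)-2-methylcyclopent-1-ene-1-carbaldehyde | CC1=C(C=O)[C@@H](CC1)C(=C)CCCO | intermediate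
7 | (S)-2-methyl-5-(5-oxopent-1-en-2-yl)cyclopent-1-ene-1-carbaldehyde | CC1=C(C=O)[C@@H](CC1)C(=C)CCC=O | intermediate
8 | trimethyl phosphonoacetate | COC(=O)CP(=O)(OC)OC | starting material
9 | (iodomethyl)trimethylsilane | C[Si](C)(C)CI | starting material
10 | methyl 2-(dimethoxyphosphoryl)-3-(trimethylsilyl)propanoate (racemic) | COC(=O)C(C[Si](C)(C)C)P(=O)(OC)OC | intermediate
11 | methyl 6-[(S)-2-formyl-3-methylcyclopent-2-en-1-yl]-2-[(trimethylsilyl)methyl]hepta-2,6-dienoate (E/Z) | CC1=C(C=O)[C@@H](CC1)C(=C)CCC=C(C[Si](C)(C)C)C(=O)OC | intermediate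
12 | potassium dienolate of 11 (O–C6=C5, C4=C3) | [K+].[O-]C=C1C(C)=CC[C@H]1C(=C)CCC=C(C[Si](C)(C)C)C(=O)OC | intermediate
13 | methyl 6-[cis-2-formyl-3-methylcyclopent-3-en-1-yl]-2-[(trimethylsilyl)methyl]hepta-2,6-dienoate (1αH,5αH) | CC1=CC[C@H]([C@H]1C=O)C(=C)CCC=C(C[Si](C)(C)C)C(=O)OC | intermediate
14 | methyl 6α-hydroxy-1αH,5αH,6βH,7αH-guaia-3,10(14),11(13)-trien-12-oate | CC1=CC[C@H]2C(=C)CC[C@H]([C@H](O)[C@@H]12)C(=C)C(=O)OC | intermediate
15 | 1αH,5αH,6βH,7αH-guaia-3,10(14),11(13)-trien-12,6-olide | CC1=CC[C@H]2C(=C)CC[C@H]3C(=C)C(=O)O[C@@H]3[C@@H]12 | intermediate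
16 | 3α,4α-epoxy-1αH,5αH-guaia-10(14),11(13)-dien-12,6α-olide | C[C@@]12O[C@@H]1C[C@H]3C(=C)CC[C@H]4C(=C)C(=O)O[C@@H]4[C@@H]23 | intermediate
17 | 3α-hydroxy-1αH,5αH-guaia-4(15),10(14),11(13)-trien-12,6α-olide | C=C1[C@H](O)C[C@H]2C(=C)CC[C@H]3C(=C)C(=O)O[C@@H]3[C@@H]12 | intermediate
18 | dehydrozaluzanin C (3-oxo-1αH,5αH-guaia-4(15),10(14),11(13)-trien-12,6α-olide) | C=C1C(=O)C[C@H]2C(=C)CC[C@H]3C(=C)C(=O)O[C@@H]3[C@@H]12 | intermediate
19 | 3-(trimethylsilyloxy)guaia-2,4(15),10(14),11(13)-tetraen-12,6α-olide | C=C1C(O[Si](C)(C)C)=C[C@H]2C(=C)CC[C@H]3C(=C)C(=O)O[C@@H]3[C@@H]12 | intermediate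
20 | 2α-(trimethylsilyloxy)dehydrozaluzanin C | C=C1C(=O)[C@H](O[Si](C)(C)C)[C@H]2C(=C)CC[C@H]3C(=C)C(=O)O[C@@H]3[C@@H]12 | intermediate
21 | 2α-hydroxydehydrozaluzanin C | C=C1C(=O)[C@H](O)[C@H]2C(=C)CC[C@H]3C(=C)C(=O)O[C@@H]3[C@@H]12 | intermediate
22 | 2,3-dioxo-1αH,5αH-guaia-4(15),10(14),11(13)-trien-12,6α-olide | C=C1C(=O)C(=O)[C@H]2C(=C)CC[C@H]3C(=C)C(=O)O[C@@H]3[C@@H]12 | intermediate
23 | 2-hydroxy-3-oxo-5αH-guaia-1,4(15),10(14),11(13)-tetraen-12,6α-olide (diosphenol diene) | C=C1C(=O)C(O)=C2C(=C)CC[C@H]3C(=C)C(=O)O[C@@H]3[C@@H]12 | intermediate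
24 | CNP0269880.2 | C=C1C(=O)[C@]2(O)C3=C(CC[C@H]4C(=C)C(=O)O[C@@H]4[C@@H]13)CC[C@]21C(=O)C[C@H]2C(=C)CC[C@H]3C(=C)C(=O)O[C@@H]3[C@H]21 | target

**Total step count:** 14.
**Longest linear sequence:** 13 (steps 1–4 and 6–14, from (R)-limonene).

**Steps most likely to fail**

1. **Step 14.**
   - What may go wrong:
     - The diene may dimerise through its own exocyclic enone.
     - The enol may be over-oxidised by the periodinane.
     - The cycloaddition may be slow, because two fully substituted carbons (C2 and C4') must be joined.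
     - The diene may be attacked on its other face.
   - Fallback: it sets out from 19 and comes back at 24. Saegusa–Ito dehydrogenation of 19 with Pd(OAc)2 in MeCN should give the cross-conjugated dienone F7, which has only hydrogen at the diene terminus C2. Its Diels–Alder reaction with 18 should give the 2-deoxy adduct F8. The doubly activated C2–H is then removed with KHMDS at −78 °C, and the extended enolate is hydroxylated at its α-carbon with 2-(phenylsulfonyl)-3-phenyloxaziridine to give 24.

2. **Step 8.**
   - What may go wrong: the ester-deactivated allylsilane may react too slowly, so that the Lewis acid isomerises or epimerises the aldehyde first. Protodesilylation may occur. The ring may close to the cis-fused lactone.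
   - Fallback: it sets out from 7 and comes back at 15, and it replaces the polar closure by a ketyl radical closure of the same bond.
     - Horner–Wadsworth–Emmons reaction of 7 with trimethyl 2-phosphonopropionate gives the (E)-2-methylenoate enal F3.
     - Deconjugative protonation as in step 7 gives the cis aldehyde F4.
     - SmI2 in THF/t-BuOH converts the aldehyde into its ketyl, which adds 7-exo-trig to the enoate β-carbon with the usual anti preference, and lactonisation gives the 11,13-dihydrolactone F5.
     - LDA and PhSeBr give the 11-phenylselenide F6.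
     - H2O2 triggers selenoxide syn-elimination toward the methyl group to give 15.

3. **Step 7.**
   - What may go wrong: protonation may take place at the γ-carbon, which returns the conjugated enal. Deprotonation may occur partly at the C15 methyl group. The aldehyde may epimerise at C5 or re-conjugate during isolation.
   - Fallback: it sets out from 11 and comes back at 13. Dienolate 12 is trapped with Ac2O as the dienol acetate F1. NaBH4 in EtOH/THF at 0 °C then cleaves the acetate, and the β,γ-unsaturated aldehyde released by α-protonation is reduced at once to the stable homoallylic alcohol F2, which can be purified. Dess–Martin oxidation immediately before step 8 gives 13.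

**Further compounds**

F1 | step 7 | dienol acetate of 11 | CC(=O)OC=C1C(C)=CC[C@H]1C(=C)CCC=C(C[Si](C)(C)C)C(=O)OC
F2 | step 7 | methyl 6-[cis-2-(hydroxymethyl)-3-methylcyclopent-3-en-1-yl]-2-[(trimethylsilyl)methyl]hepta-2,6-dienoate | CC1=CC[C@H]([C@H]1CO)C(=C)CCC=C(C[Si](C)(C)C)C(=O)OC
F3 | step 8 | methyl (E)-6-[(S)-2-formyl-3-methylcyclopent-2-en-1-yl]-2-methylhepta-2,6-dienoate | CC1=C(C=O)[C@@H](CC1)C(=C)CC/C=C(\C)C(=O)OC
F4 | step 8 | methyl (E)-6-[cis-2-formyl-3-methylcyclopent-3-en-1-yl]-2-methylhepta-2,6-dienoate | CC1=CC[C@H]([C@H]1C=O)C(=C)CC/C=C(\C)C(=O)OC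
F5 | step 8 | 1αH,5αH,6βH,7αH-guaia-3,10(14)-dien-12,6-olide (C11 epimers) | CC1=CC[C@H]2C(=C)CC[C@H]3C(C)C(=O)O[C@@H]3[C@@H]12
F6 | step 8 | 11-(phenylselanyl)-1αH,5αH,6βH,7αH-guaia-3,10(14)-dien-12,6-olide | CC1=CC[C@H]2C(=C)CC[C@H]3C(C)([Se]c4ccccc4)C(=O)O[C@@H]3[C@@H]12
F7 | step 14 | 3-oxo-5αH-guaia-1,4(15),10(14),11(13)-tetraen-12,6α-olide | C=C1C(=O)C=C2C(=C)CC[C@H]3C(=C)C(=O)O[C@@H]3[C@@H]12
F8 | step 14 | 2-deoxy Diels–Alder adduct (2αH) | C=C1C(=O)[C@@H]2C3=C(CC[C@H]4C(=C)C(=O)O[C@@H]4[C@@H]13)CC[C@]21C(=O)C[C@H]2C(=C)CC[C@H]3C(=C)C(=O)O[C@@H]3[C@H]21
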